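Do not take a flat curve for an empty flask. In the winter run the left-handed substrate stands near 22.3% of the two charged together from 10.0 s on, so plenty remains, yet the reaction has stopped. Read the stop as the death of the catalyst.

| flask | left-handed substrate | right-handed substrate | coupling partner | free catalyst | remark | time |
|---|---|---|---|---|---|---|
| autumn | 0.13 M | 0.13 M | 1.2 equiv | 15 mol% | run made earlier |  |
| winter | 0.20 M | 0.20 M | 2.4 equiv | 15 mol% | run made earlier |  |
| Tuesday's | 0.20 M | 0.20 M | 1.20 equiv | 15 mol% |  | 5.0 min |
| Wednesday's | 0.20 M | 0.20 M | 1.20 equiv | 10 mol% |  | 5.0 min |

- autumn (time / s: right-handed substrate / %, left-handed substrate / %, left-handed product / %): 10.0: 49.5, 34.1, 16.2; 12.0: 49.3, 33.3, 17.6; 25.0: 49.5, 30.9, 19.6; 60.0: 49.2, 30.3, 19.7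
- winter (time / s: right-handed substrate / %, left-handed substrate / %, left-handed product / %): 10.0: 48.5, 22.8, 26.7; 20.0: 47.8, 21.3, 28.0; 40.0: 47.5, 23.3, 27.0; 60.0: 48.2, 21.7, 27.5

(readings scatter by 0.5 percentage points)

- free catalyst is single-handed; left-handed substrate and right-handed substrate are mirror images of each other, charged as a racemate, each of them at the stated concentration
- the numbers in the tables scatter by 0.5 percentage points (one standard deviation)
- steps that have been proposed: coupling partner + free catalyst + right-handed substrate -> free catalyst + right-handed product; coupling partner -> decomposed reagent; coupling partner + free catalyst -> spent catalyst; coupling partner + free catalyst + left-handed substrate -> free catalyst + left-handed product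
- an excess is the difference of the two amounts in percent of their sum
- an excess is below zero if the other one leads

1. the winner by excess of right-handed substrate over left-handed substrate among what is left of the two; "neither" if no more than 2 percentage points parts them (Tuesday's / Wednesday's / neither)
2. excess of right-handed substrate over left-handed substrate among what is left of the two at the end, Tuesday's
3. excess of right-handed substrate over left-handed substrate among what is left of the two at the end, Wednesday's

Integrate in closed form. On the proposed steps, ln[left-handed substrate] falls at a rate proportional to [coupling partner][free catalyst], and [free catalyst] falls at a rate proportional to [coupling partner][free catalyst]. Divide one by the other and both the clock and the partner cancel: ln(charged [left-handed substrate] / [left-handed substrate]) = G × (charged [free catalyst] − [free catalyst]). Winter's plateau gives 27.0 /M, the catalyst's lifetime yield G, the logarithmic substrate loss per molar of catalyst killed.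

Autumn's plateau, 30.6%, gives a second value, 25.2 /M, which is lower. Autumn charged less partner, 0.156 M against 0.480 M, and a run whose catalyst outlives its partner reads short, but the gap of 1.80 /M may also be scatter on autumn's two plateau readings, and these two runs do not tell which. Keep winter's G, whose logarithm is larger, so the same scatter weighs less on it.

Pooling both runs, with 48.0% and 49.4% of right-handed substrate, gives a reading of the selectivity factor of 24.3.

Assume the catalyst dies in both new flasks. Tuesday's then leaves 22.3% left-handed and 48.4% right-handed substrate, an excess of 36.9%. Wednesday's leaves 29.2% and 48.9%, an excess of 25.3%. Tuesday's wins by 12 percentage points.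

The forecast says Tuesday's, with 36% (31% to 39%) and 25% (21% to 28%), on this ground: “conversion is set mainly by catalyst death through the partner”. The flask gives Tuesday's, with 36.1% and 24.7%.

    coupling partner + free catalyst + right-handed substrate → free catalyst + right-handed product (k = 1.70 /M²/s)
    coupling partner → decomposed reagent (k = 0.0170 /s)
    coupling partner + free catalyst → spent catalyst (k = 1.40 /M/s)
    coupling partner + free catalyst + left-handed substrate → free catalyst + left-handed product (k = 37.0 /M²/s)

Put Tuesday's left-handed substrate, 22.6%, back into the law: it gives 26.4 /M, beside 27.0 /M. For the neighbour of Tuesday's charged with 6 mol% of free catalyst, G gives 36.2% left-handed substrate, and that flask holds 36.4%. Tuesday's flask is at rest at 5.00 min, keeping 0.199% of its coupling partner and 0.0475% of its free catalyst. Wednesday's keeps 0.317% and 0%. Ten times the time changes neither excess: Wednesday's reads 24.7% and Tuesday's 36.1%.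

The data are simulated with constants of no real substance; noise was put on by code.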